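**Retrosynthetic overview**
1. Scolopendrine comes from the 8‑hydroxy‑2‑quinolinone 20 by O‑sulfation at C8–OH and then O‑debenzylation at C4'. The two phenols stay distinguishable throughout: C8–O as benzenesulfonate, C4'–O as benzyl ether.
2. The pyridone ring is opened at C3–C4, formed by an intermolecular aldol addition of the lithium enolate of methyl methoxyacetate to 2‑nitrobenzaldehyde 12, and at N1–C2, formed by nitro reduction and lactamisation. Dehydration then aromatises the ring.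
3. Aldehyde 12 comes from ester 10. The diarylmethane bond of 10 is made by an sp3–sp2 Suzuki coupling of benzylic bromide 9 with boronic acid 5.
4. Bromide 9 derives from 3‑hydroxy‑4‑methyl‑2‑nitrobenzoic acid, which already carries all four contiguous substituents. Boronic acid 5 derives from 4‑bromoguaiacol.
5. Ring order: both benzene rings are bought. The pyridone ring is the only ring built (steps 9–11).

**Assumption:** the target SMILES contains no stereocentre, so the compound is achiral and needs no stereocontrol. It is delivered as the free hydrogen sulfate as drawn.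

**Step 1**
Reactants: 1 4‑bromo‑2‑methoxyphenol
Product: 2 1‑(benzyloxy)‑4‑bromo‑2‑methoxybenzene
Conditions: BnBr, K2CO3, acetone, reflux
Reagents that add atoms: benzyl bromide BrCc1ccccc1
Why: Williamson ether synthesis (SN2 of the phenoxide on BnBr) installs a benzyl ether that survives every later step and is removed last by hydrogenolysis.

**Step 2**
Reactants: 2 1‑(benzyloxy)‑4‑bromo‑2‑methoxybenzene
Product: 5 [4‑(benzyloxy)‑3‑methoxyphenyl]boronic acid, via aryllithium 3 (not isolated), via lithium aryltriisopropoxyborate 4 (not isolated)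
Conditions: n‑BuLi, THF, −78 °C; B(OiPr)3, −78 °C → rt; 1 M HCl
Reagents that add atoms: triisopropyl borate CC(C)OB(OC(C)C)OC(C)C; water O
Why: Lithiation–borylation works because Br/Li exchange at −78 °C outruns benzylic deprotonation, and the ate complex hydrolyses to the boronic acid.

**Step 3**
Reactants: 6 3‑hydroxy‑4‑methyl‑2‑nitrobenzoic acid
Product: 7 methyl 3‑hydroxy‑4‑methyl‑2‑nitrobenzoate
Conditions: MeOH, cat. H2SO4, reflux
Reagents that add atoms: methanol CO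
Why: Fischer esterification in excess methanol masks the acid as an ester that tolerates radical bromination and cross‑coupling.

**Step 4**
Reactants: 7 methyl 3‑hydroxy‑4‑methyl‑2‑nitrobenzoate
Product: 8 methyl 4‑methyl‑2‑nitro‑3‑[(phenylsulfonyl)oxy]benzoate
Conditions: PhSO2Cl, K2CO3, acetone, reflux
Reagents that add atoms: benzenesulfonyl chloride O=S(=O)(Cl)c1ccccc1
Why: O‑sulfonylation of the acidic nitrophenol gives a protecting group with no abstractable benzylic C–H (unlike tosyl, benzyl or MOM) that is orthogonal to the benzyl ether.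

**Step 5**
Reactants: 8 methyl 4‑methyl‑2‑nitro‑3‑[(phenylsulfonyl)oxy]benzoate
Product: 9 methyl 4‑(bromomethyl)‑2‑nitro‑3‑[(phenylsulfonyl)oxy]benzoate
Conditions: NBS (1.05 equiv), AIBN (5 mol %), PhCF3, 85 °C
Reagents that add atoms: N‑bromosuccinimide O=C1CCC(=O)N1Br
Why: Wohl–Ziegler bromination attacks the only benzylic C–H in the molecule, and the electron‑poor ring slows a second bromination.

**Step 6**
Reactants: 9 methyl 4‑(bromomethyl)‑2‑nitro‑3‑[(phenylsulfonyl)oxy]benzoate; 5 [4‑(benzyloxy)‑3‑methoxyphenyl]boronic acid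
Product: 10 methyl 4‑[4‑(benzyloxy)‑3‑methoxybenzyl]‑2‑nitro‑3‑[(phenylsulfonyl)oxy]benzoate
Conditions: Pd(OAc)2 (2 mol %), PPh3 (4 mol %), K3PO4, toluene, 80 °C, Ar
Reagents that add atoms: none
Why: In this sp3–sp2 Suzuki–Miyaura coupling, oxidative addition into the benzylic C–Br bond is far faster than into the aryl sulfonate with PPh3, and the non‑aqueous phosphate base spares ester and sulfonate.

**Step 7**
Reactants: 10 methyl 4‑[4‑(benzyloxy)‑3‑methoxybenzyl]‑2‑nitro‑3‑[(phenylsulfonyl)oxy]benzoate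
Product: 11 6‑[4‑(benzyloxy)‑3‑methoxybenzyl]‑3‑(hydroxymethyl)‑2‑nitrophenyl benzenesulfonate
Conditions: DIBAL‑H (2.3 equiv), CH2Cl2, −78 → −40 °C; aq. Rochelle salt
Reagents that add atoms: none
Why: Hydride reduction of the ester with DIBAL‑H at low temperature leaves the nitro group, aryl sulfonate and benzyl ether untouched.

**Step 8**
Reactants: 11 6‑[4‑(benzyloxy)‑3‑methoxybenzyl]‑3‑(hydroxymethyl)‑2‑nitrophenyl benzenesulfonate
Product: 12 6‑[4‑(benzyloxy)‑3‑methoxybenzyl]‑3‑formyl‑2‑nitrophenyl benzenesulfonate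
Conditions: Dess–Martin periodinane, CH2Cl2, rt
Reagents that add atoms: none
Why: Dess–Martin oxidation stops cleanly at the aldehyde even for electron‑poor benzylic alcohols and does not touch the diarylmethane CH2.

**Step 9**
Reactants: 12 6‑[4‑(benzyloxy)‑3‑methoxybenzyl]‑3‑formyl‑2‑nitrophenyl benzenesulfonate; 13 methyl methoxyacetate
Product: 15 methyl 3‑{4‑[4‑(benzyloxy)‑3‑methoxybenzyl]‑2‑nitro‑3‑[(phenylsulfonyl)oxy]phenyl}‑3‑hydroxy‑2‑methoxypropanoate (racemic syn/anti mixture), via lithium enolate 14 (not isolated)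
Conditions: LDA (commercial solution, 1.25 equiv), 13 (1.3 equiv), THF, −78 °C; add 12, −78 °C, 30 min; AcOH quench at −78 °C
Reagents that add atoms: none
Why: This intermolecular aldol addition forges C3–C4 because carbonyl addition of the preformed ester enolate at −78 °C outruns any C–H deprotonation, and the two new stereocentres are set unselectively but both become sp2 in step 11.

**Step 10**
Reactants: 15 aldol adduct
Product: 17 7‑[4‑(benzyloxy)‑3‑methoxybenzyl]‑4‑hydroxy‑3‑methoxy‑2‑oxo‑1,2,3,4‑tetrahydroquinolin‑8‑yl benzenesulfonate (diastereomer mixture), via amino ester 16 (not isolated)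
Conditions: Fe powder, AcOH–EtOH (1:3), 75 °C
Reagents that add atoms: none
Why: Béchamp‑type nitro reduction spares the benzyl ether and sulfonate, the aniline lactamises onto the saturated ester (6‑exo‑trig) with no alkene‑geometry problem, and any 19 already formed is carried along.

**Step 11**
Reactants: 17 4‑hydroxy‑3,4‑dihydroquinolinone
Product: 19 7‑[4‑(benzyloxy)‑3‑methoxybenzyl]‑3‑methoxy‑2‑oxo‑1,2‑dihydroquinolin‑8‑yl benzenesulfonate, via C4 mesylate 18 (not isolated)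
Conditions: MsCl, Et3N, CH2Cl2, 0 °C; then DBU, rt
Reagents that add atoms: none
Why: Mesylation followed by E1cB/E2 elimination of the C3–H alpha to the lactam completes the aldol condensation, is driven by aromatisation to the 2‑quinolinone, and erases both stereocentres.

**Step 12**
Reactants: 19 8‑benzenesulfonate quinolinone
Product: 20 7‑[4‑(benzyloxy)‑3‑methoxybenzyl]‑8‑hydroxy‑3‑methoxyquinolin‑2(1H)‑one
Conditions: 2 M aq. NaOH, 1,4‑dioxane, 90 °C, Ar; then 1 M HCl to pH 5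
Reagents that add atoms: none
Why: Alkaline hydrolysis of the aryl sulfonate proceeds by hydroxide attack at sulfur with S–O cleavage, the alcohol‑free medium forms no alkylating sulfonate ester, and the ethers and lactam are inert.

**Step 13**
Reactants: 20 8‑hydroxyquinolinone
Product: 22 sodium 7‑[4‑(benzyloxy)‑3‑methoxybenzyl]‑3‑methoxy‑2‑oxo‑1,2‑dihydroquinolin‑8‑yl sulfate, via pyridinium sulfate 21 (not isolated)
Conditions: SO3·pyridine (5 equiv), pyridine, 45 °C; aq. NaHCO3 to pH 8; C18 chromatography (H2O–MeOH)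
Reagents that add atoms: sulfur trioxide–pyridine complex [O-]S(=O)(=O)[n+]1ccccc1; sodium hydrogen carbonate [Na+].OC([O-])=O
Why: O‑sulfation hits the only free phenol, any sulfation at the lactam oxygen is reversed in the bicarbonate work‑up, and that work‑up also replaces pyridinium (a poison for the next hydrogenolysis) by sodium.

**Step 14**
Reactants: 22 sodium sulfate, benzyl ether
Product: 24 scolopendrine, 7‑(4‑hydroxy‑3‑methoxybenzyl)‑3‑methoxy‑2‑oxo‑1,2‑dihydroquinolin‑8‑yl hydrogen sulfate, via scolopendrine sodium salt 23 (not isolated)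
Conditions: H2 (1 atm), 10 % Pd/C, MeOH, rt; filter; C18 column, wash with cold 0.01 M aq. HCl, elute H2O–MeOH, lyophilise cold
Reagents that add atoms: none
Why: Neutral catalytic hydrogenolysis cleaves only the O‑benzyl group (aryl sulfate salts and 2‑quinolinones survive 1 atm H2), and the brief cold acid wash exchanges Na+ for H+ without hydrolysing the sulfate.

**Compound list**
1 | 4‑bromo‑2‑methoxyphenol | COc1cc(Br)ccc1O | starting material
2 | 1‑(benzyloxy)‑4‑bromo‑2‑methoxybenzene | COc1cc(Br)ccc1OCc1ccccc1 | intermediate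
3 | [4‑(benzyloxy)‑3‑methoxyphenyl]lithium | [Li]c1ccc(OCc2ccccc2)c(OC)c1 | intermediate
4 | lithium [4‑(benzyloxy)‑3‑methoxyphenyl]triisopropoxyborate | [Li+].COc1cc(ccc1OCc1ccccc1)[B-](OC(C)C)(OC(C)C)OC(C)C | intermediate
5 | [4‑(benzyloxy)‑3‑methoxyphenyl]boronic acid | COc1cc(B(O)O)ccc1OCc1ccccc1 | intermediate
6 | 3‑hydroxy‑4‑methyl‑2‑nitrobenzoic acid | Cc1ccc(C(=O)O)c([N+](=O)[O-])c1O | starting material
7 | methyl 3‑hydroxy‑4‑methyl‑2‑nitrobenzoate | COC(=O)c1ccc(C)c(O)c1[N+](=O)[O-] | intermediate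
8 | methyl 4‑methyl‑2‑nitro‑3‑[(phenylsulfonyl)oxy]benzoate | COC(=O)c1ccc(C)c(OS(=O)(=O)c2ccccc2)c1[N+](=O)[O-] | intermediate
9 | methyl 4‑(bromomethyl)‑2‑nitro‑3‑[(phenylsulfonyl)oxy]benzoate | COC(=O)c1ccc(CBr)c(OS(=O)(=O)c2ccccc2)c1[N+](=O)[O-] | intermediate
10 | methyl 4‑[4‑(benzyloxy)‑3‑methoxybenzyl]‑2‑nitro‑3‑[(phenylsulfonyl)oxy]benzoate | COC(=O)c1ccc(Cc2ccc(OCc3ccccc3)c(OC)c2)c(OS(=O)(=O)c2ccccc2)c1[N+](=O)[O-] | intermediate
11 | 6‑[4‑(benzyloxy)‑3‑methoxybenzyl]‑3‑(hydroxymethyl)‑2‑nitrophenyl benzenesulfonate | OCc1ccc(Cc2ccc(OCc3ccccc3)c(OC)c2)c(OS(=O)(=O)c2ccccc2)c1[N+](=O)[O-] | intermediate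
12 | 6‑[4‑(benzyloxy)‑3‑methoxybenzyl]‑3‑formyl‑2‑nitrophenyl benzenesulfonate | O=Cc1ccc(Cc2ccc(OCc3ccccc3)c(OC)c2)c(OS(=O)(=O)c2ccccc2)c1[N+](=O)[O-] | intermediate
13 | methyl methoxyacetate | COCC(=O)OC | starting material
14 | lithium enolate of methyl methoxyacetate | [Li+].[O-]C(OC)=COC | intermediate
15 | methyl 3‑{4‑[4‑(benzyloxy)‑3‑methoxybenzyl]‑2‑nitro‑3‑[(phenylsulfonyl)oxy]phenyl}‑3‑hydroxy‑2‑methoxypropanoate (racemic syn/anti mixture) | COC(=O)C(OC)C(O)c1ccc(Cc2ccc(OCc3ccccc3)c(OC)c2)c(OS(=O)(=O)c2ccccc2)c1[N+](=O)[O-] | intermediate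
16 | methyl 3‑{2‑amino‑4‑[4‑(benzyloxy)‑3‑methoxybenzyl]‑3‑[(phenylsulfonyl)oxy]phenyl}‑3‑hydroxy‑2‑methoxypropanoate (mixture) | COC(=O)C(OC)C(O)c1ccc(Cc2ccc(OCc3ccccc3)c(OC)c2)c(OS(=O)(=O)c2ccccc2)c1N | intermediate
17 | 7‑[4‑(benzyloxy)‑3‑methoxybenzyl]‑4‑hydroxy‑3‑methoxy‑2‑oxo‑1,2,3,4‑tetrahydroquinolin‑8‑yl benzenesulfonate (mixture) | COC1C(O)c2ccc(Cc3ccc(OCc4ccccc4)c(OC)c3)c(OS(=O)(=O)c3ccccc3)c2NC1=O | intermediate
18 | 7‑[4‑(benzyloxy)‑3‑methoxybenzyl]‑3‑methoxy‑4‑[(methylsulfonyl)oxy]‑2‑oxo‑1,2,3,4‑tetrahydroquinolin‑8‑yl benzenesulfonate (mixture) | COC1C(OS(C)(=O)=O)c2ccc(Cc3ccc(OCc4ccccc4)c(OC)c3)c(OS(=O)(=O)c3ccccc3)c2NC1=O | intermediate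
19 | 7‑[4‑(benzyloxy)‑3‑methoxybenzyl]‑3‑methoxy‑2‑oxo‑1,2‑dihydroquinolin‑8‑yl benzenesulfonate | COc1cc2ccc(Cc3ccc(OCc4ccccc4)c(OC)c3)c(OS(=O)(=O)c3ccccc3)c2[nH]c1=O | intermediate
20 | 7‑[4‑(benzyloxy)‑3‑methoxybenzyl]‑8‑hydroxy‑3‑methoxyquinolin‑2(1H)‑one | COc1cc2ccc(Cc3ccc(OCc4ccccc4)c(OC)c3)c(O)c2[nH]c1=O | intermediate
21 | pyridinium 7‑[4‑(benzyloxy)‑3‑methoxybenzyl]‑3‑methoxy‑2‑oxo‑1,2‑dihydroquinolin‑8‑yl sulfate | COc1cc2ccc(Cc3ccc(OCc4ccccc4)c(OC)c3)c(OS(=O)(=O)[O-])c2[nH]c1=O.c1cc[nH+]cc1 | intermediate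
22 | sodium 7‑[4‑(benzyloxy)‑3‑methoxybenzyl]‑3‑methoxy‑2‑oxo‑1,2‑dihydroquinolin‑8‑yl sulfate | COc1cc2ccc(Cc3ccc(OCc4ccccc4)c(OC)c3)c(OS(=O)(=O)[O-])c2[nH]c1=O.[Na+] | intermediate
23 | sodium 7‑(4‑hydroxy‑3‑methoxybenzyl)‑3‑methoxy‑2‑oxo‑1,2‑dihydroquinolin‑8‑yl sulfate | COc1cc2ccc(Cc3ccc(O)c(OC)c3)c(OS(=O)(=O)[O-])c2[nH]c1=O.[Na+] | intermediate
24 | scolopendrine (achiral) | COc1cc(Cc2ccc3cc(OC)c(=O)[nH]c3c2OS(=O)(=O)O)ccc1O | target

**Totals:** 14 steps in all. The longest linear sequence is 12 steps (6 → 24, steps 3–14). The boronic acid branch adds 2 steps.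

**Three steps most likely to fail**

Step 6 (benzylic Suzuki coupling). The risks are homocoupling of the electron‑poor benzylic bromide and loss of the activated sulfonate. The fallback sets out from 9 and comes back at 10.
- Bromide 9 is oxidised with N‑methylmorpholine N‑oxide (MeCN, 4 Å sieves, rt) to methyl 4‑formyl‑2‑nitro‑3‑[(phenylsulfonyl)oxy]benzoate F1.
- Boronic acid 5 is added to the formyl group under palladium catalysis (PdCl2, P(1‑naphthyl)3, K2CO3, THF, 65 °C). This 1,2‑addition works well on nitrobenzaldehydes. It gives racemic methyl 4‑{[4‑(benzyloxy)‑3‑methoxyphenyl](hydroxy)methyl}‑2‑nitro‑3‑[(phenylsulfonyl)oxy]benzoate F2.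
- Ionic hydrogenation (Et3SiH, TFA, CH2Cl2, 0 °C) through the alkoxy‑stabilised benzhydryl cation then delivers 10.

Step 9 (aldol addition). The risks are enolate basicity toward the diarylmethane CH2 para to the formyl group, electron transfer to the nitroarene, and retro‑aldol on work‑up. The fallback sets out from 12 and comes back at 19.
- The nitro group of 12 is reduced first (Fe, NH4Cl, EtOH–H2O, 70 °C) to 2‑amino‑6‑[4‑(benzyloxy)‑3‑methoxybenzyl]‑3‑formylphenyl benzenesulfonate F3.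
- F3 is N‑acylated at once with methoxyacetyl chloride (pyridine, CH2Cl2, 0 °C) to 6‑[4‑(benzyloxy)‑3‑methoxybenzyl]‑3‑formyl‑2‑(2‑methoxyacetamido)phenyl benzenesulfonate F4.
- t‑BuOK in THF/t‑BuOH (0 °C → rt) closes C3–C4 by a Camps‑type intramolecular aldol condensation and gives 19 directly. Any material that loses the sulfonate here is simply 20.

Step 13 (sulfation). The risks are the hindered, hydrogen‑bonded 8‑OH and the isolation of a very polar salt. The fallback sets out from 20 and comes back at 24.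
- Phenol 20 is treated with 2,2,2‑trichloroethyl chlorosulfate (Et3N, DMAP, THF, rt). This gives the neutral, silica‑stable diester 7‑[4‑(benzyloxy)‑3‑methoxybenzyl]‑3‑methoxy‑2‑oxo‑1,2‑dihydroquinolin‑8‑yl 2,2,2‑trichloroethyl sulfate F5.
- Transfer hydrogenolysis (10 % Pd/C, HCO2NH4, MeOH, rt) removes the trichloroethyl and benzyl groups together. This gives ammonium 7‑(4‑hydroxy‑3‑methoxybenzyl)‑3‑methoxy‑2‑oxo‑1,2‑dihydroquinolin‑8‑yl sulfate F6.
- The cold 0.01 M HCl / C18 treatment of step 14 converts F6 into 24.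

**Further compounds**
F1 | step 6 | methyl 4‑formyl‑2‑nitro‑3‑[(phenylsulfonyl)oxy]benzoate | COC(=O)c1ccc(C=O)c(OS(=O)(=O)c2ccccc2)c1[N+](=O)[O-]
F2 | step 6 | methyl 4‑{[4‑(benzyloxy)‑3‑methoxyphenyl](hydroxy)methyl}‑2‑nitro‑3‑[(phenylsulfonyl)oxy]benzoate (racemic) | COC(=O)c1ccc(C(O)c2ccc(OCc3ccccc3)c(OC)c2)c(OS(=O)(=O)c2ccccc2)c1[N+](=O)[O-]
F3 | step 9 | 2‑amino‑6‑[4‑(benzyloxy)‑3‑methoxybenzyl]‑3‑formylphenyl benzenesulfonate | O=Cc1ccc(Cc2ccc(OCc3ccccc3)c(OC)c2)c(OS(=O)(=O)c2ccccc2)c1N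
F4 | step 9 | 6‑[4‑(benzyloxy)‑3‑methoxybenzyl]‑3‑formyl‑2‑(2‑methoxyacetamido)phenyl benzenesulfonate | COCC(=O)Nc1c(C=O)ccc(Cc2ccc(OCc3ccccc3)c(OC)c2)c1OS(=O)(=O)c1ccccc1
F5 | step 13 | 7‑[4‑(benzyloxy)‑3‑methoxybenzyl]‑3‑methoxy‑2‑oxo‑1,2‑dihydroquinolin‑8‑yl 2,2,2‑trichloroethyl sulfate | COc1cc2ccc(Cc3ccc(OCc4ccccc4)c(OC)c3)c(OS(=O)(=O)OCC(Cl)(Cl)Cl)c2[nH]c1=O
F6 | step 13 | ammonium 7‑(4‑hydroxy‑3‑methoxybenzyl)‑3‑methoxy‑2‑oxo‑1,2‑dihydroquinolin‑8‑yl sulfate | COc1cc2ccc(Cc3ccc(O)c(OC)c3)c(OS(=O)(=O)[O-])c2[nH]c1=O.[NH4+]
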